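## Structural features

The target is built on a central benzene (ring C) whose two meta oxygens each close a 2,3-dihydrofuran (furans A and B) onto the neighbouring carbons. Around ring C the substituents run: O of furan A, H, O of furan B, C3 of furan B, a CH2 group, C3 of furan A. Each dihydrofuran carries a 4-hydroxyphenyl group on C2 and a 3,5-dioxygenated phenyl group on C3, trans to one another. The C3 aryl of furan A is a free 3,5-dihydroxyphenyl group; that of furan B (ring B) is tied back through its ortho carbon to a CH(2,4-dihydroxyphenyl) unit and the ring C CH2 group, which closes a seven-membered ring over ring C, C3 of furan B and ring B. There are five stereocentres, all R: C2/C3 of each furan are adjacent pairs, and the seven-ring methine stands 1,4 to C3 of furan B across ring B. The fragile elements are the eight phenols, the two C2–O bonds (para-oxybenzylic aryl ethers that ionise under Lewis acids) and the electron-rich resorcinol rings, which compete for any electrophile. The real difficulty lies in the two C3–aryl bonds: each joins a stereogenic diarylmethine on the crowded ring C to the one carbon of a 3,5-dioxyphenyl ring that is meta to both oxygens, where Friedel–Crafts chemistry cannot reach. Without the seven-ring bridge, ring C and its two furans have a twofold axis through the CH2-bearing carbon and the C–H carbon between the oxygens; the key step uses this by adding the same aryl group, under one chiral rhodium catalyst, to the two C4 carbons of a ring C bis-coumarin, which flank the side-chain carbon and later become the two C3 atoms.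

## Logic of the disconnections

**24 ⇒ 23.** The eight O–methyl bonds are cut. Methyl ethers are the only phenol protection that survives every reagent between the key step and the end. The demand on the forward step is that dealkylation leaves, or lets re-form, the two benzylic C2–O bonds; it is therefore placed after the alkene has been consumed, so that a C2 cation has no partner other than its own ring C oxygen.

**23 ⇒ 22.** The bond between the ortho carbon of ring B and the seven-ring methine is cut. It is the one aryl–carbon bond of the skeleton that matches Friedel–Crafts polarity: the cation is stabilised by the 2,4-dioxygenated ring and the attacking carbon is ortho and para to two methoxy groups. This removes a ring and a stereocentre and restores the twofold symmetry, so the two 3,5-dimethoxyphenyl groups of 22 are homotopic and no choice between them arises. The forward step must protonate the alkene at the carbon next to ring C, close the seven-membered ring with the correct face, and not ionise the C2–O bonds.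

**22 ⇒ 19 + 21 (21 ⇒ 20).** The alkene is cut. The carbonyl is placed on the ring C side because a small phosphonate carbanion meets a hindered aldehyde more easily than the reverse. The alkene geometry is irrelevant to the next step. The demand is olefination of an aldehyde flanked by two methines.

**19 ⇒ 18 ⇒ 17.** No skeletal bond is cut; the side chain is returned to the ester level. An ester is the one simple hydroxyl protection that survives the Lewis acids and the heat used to build the bis-coumarin.

**17 ⇒ 14 + 15 (through 16).** Both C2–aryl bonds are cut and each C2 becomes a carboxyl-bearing carbon, a radical precursor. This removes two stereocentres, which need not be controlled in 14 because they are re-set trans to the C3 aryl groups. The aryl donor 15 carries three 4-methoxyphenyl groups on one boroxine ring, so a single molecule of it covers both sites. The forward step must couple twice, and radical capture by nickel must outrun loss of the C3 hydrogen to a benzofuran.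

**14 ⇒ 12 (through 13) ⇒ 10 (through 11).** Both C2–O bonds are cut to a phenoxide and an α-bromo acid, which re-folds to a six-membered aryl lactone; then the C–Br bonds are cut. The lactone carbonyl is the carbon later lost as CO2, so the six-membered ring serves only as a template. The forward steps must brominate α to the carbonyl and not on the arenes, open the aryl lactones without cleaving the pivalate, and substitute faster than they eliminate.

**10 ⇒ 7 + 8 (through 9).** Both C4–aryl bonds are cut. The gain is large: 7 is flat and achiral, 8 is commercial, and both stereocentres come from the catalyst. The demand is a double conjugate addition beside a peri substituent with the same face at both enoates.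

**7 ⇒ 4 + 5 (through 6).** Each lactone is cut at its C3=C4 bond and its acyl–oxygen bond, leading to a salicylaldehyde and a stabilised ylide. The demand is thermal E/Z isomerisation and lactonisation at two hindered sites.

**4 ⇒ 3 ⇒ 2 ⇒ 1.** The two O–methyl bonds ortho to formyl, the two aryl–formyl bonds and the ester are cut. The O-methylated 1 is chosen over a free resorcinol for three reasons: the benzylic hydroxyl is then acylated without competition, the methoxy groups direct both formylations para to themselves (the carbons flanking the side chain), and the phenols are released by chelation exactly where the lactones need them.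

## Other disconnections considered

**Alternative 1:** The cut is the bond between ring B and C3 of furan B, together with the C2–H bond of furan B. In the forward direction A1 would arise from the aryl bromide A2, in which furan B is still an aromatic benzofuran and the side chain already carries the (R)-methine. A zerovalent palladium catalyst with a bulky phosphine would insert into the C–Br bond, add the aryl group to C3 in a 7-exo syn-carbopalladation, and a formate salt would replace palladium at C2 by hydrogen.
- In its favour: one step closes the seven-membered ring, dearomatises the furan and sets C3 and C2 of furan B. The trans relationship follows from the mechanism (syn addition, then hydride delivery with retention). No cation is involved, so the C2–O bond is never at risk.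
- Better than the chosen plan on one point: the seven-ring methine is set beforehand under reagent control, whereas step 13 of the chosen plan relies on the ring system.
- Against it here: A1 contains neither furan A nor its two aryl groups. The second dihydrofuran, with its meta-linked C3 aryl group and two more stereocentres, would have to be built afterwards on a hindered, fully elaborated core by unrelated chemistry. The twofold relationship of the C3 methines is not used.
- Mechanism: a seven-membered dearomative Heck closure onto a 2-arylbenzofuran is a demanding case of a reaction better established for smaller rings, and its face selectivity rests on a centre 1,4 to the new one.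
- Step economy: at a disadvantage, because the enantioselective synthesis of A2 and the later construction of furan A are two separate sequences. In robustness of the furan B C2–O bond it is the equal or the better.

**Alternative 2:** The cut is the C2–C3 bond of both dihydrofurans. The twofold-symmetric bis(cis-2-aryl-3-methoxycarbonyl) compound A3 would arise from the bis(aryldiazoacetate) A4, whose ring C oxygens carry 4-methoxybenzyl groups. A chiral dirhodium tetracarboxylate (divalent rhodium) would generate two carbenes, each inserting into the benzylic ether C–H bond five atoms away.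
- In its favour: two rings, two C–C bonds and four stereocentres would arise in one catalyst-controlled step, and the hidden symmetry is used as fully as in the chosen plan.
- Better than the chosen plan on two points: the C2 centres are set by the catalyst (the chosen plan sets them later by substrate control), and the 4-oxyphenyl groups need no separate arylation.
- Against it here: A3 carries an ester where the C3 aryl group must stand and has the cis relationship. Each C3 must be epimerised and converted into a meta-linked 3,5-dioxyphenyl group, so the central problem is only postponed to a double decarboxylative arylation. That arylation would pass through a benzylic radical with a β C–O bond that can fragment, and the C3 ester invites base-induced β-elimination of the aryloxide. The two carbene carbons also flank the pivaloyloxymethyl group, whose carbonyl oxygen is placed for ylide formation.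
- Mechanism: concerted carbenoid C–H insertion against carbometalation–protonation; as catalyst-controlled two-directional reactions the two are equals.
- Step economy: about level. What the insertion saves in ring construction is spent on epimerisation, hydrolysis and arylation at C3, and the end game from the side chain onwards would be the same.

**Alternative 3:** The cut is the C2–aryl bond of both dihydrofurans. A5 would arise from the diacid A6, the silyl-protected counterpart of 14, which would be activated in the flask and reduced at a cathode in the presence of a nickel–bipyridine catalyst and 4-iodoanisole A7; each C2 radical would be arylated trans to the C3 aryl group.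
- In its favour: the bonds formed are those of step 8 of the chosen plan, so the stereochemical argument is identical.
- Better than the chosen plan on two points: the cathode delivers the electrons at room temperature, without the amine base and the heating that step 8 needs, and lets the rate of radical generation be set by the current; and the silyl ether is indifferent to the hydroxide of the ring contraction.
- Against it as the strategy-defining step: it leaves open how the C3 centres with their meta-linked aryl groups arise, so A6 would most plausibly still be made by the conjugate addition and ring contraction of the chosen plan. A triisopropylsilyl ether would not survive TiCl4 and BCl3 on the way to the bis-coumarin, so a protecting-group exchange would be needed, and the bulky silyl group sits between the two reacting carbons.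
- Mechanism: equal at this bond in its product-forming part (radical capture by an arylnickel species, reductive elimination from trivalent nickel, trans selectivity from C3); the aryl group reaches nickel by oxidative addition of A7 there and by transmetalation from 15 in the chosen plan.
- Step economy: equal at the coupling itself, about two steps longer through the protecting-group exchange, and dependent on electrochemical equipment.

Key step: step 5

Remark: all five stereocentres of 24 are R and both dihydrofurans are trans; the two lactone centres of 10 are R and keep that descriptor through the ring contraction because the substituent ranking only rotates; the configuration written at the bromine- and carboxyl-bearing carbons of 12, 13, 14 and 16 is the expected one but is immaterial, since these carbons become planar radicals in step 8. Compound 15 is the cyclic anhydride (boroxine) of 4-methoxyphenylboronic acid, assumed to be bought as such; one molecule carries three transferable aryl groups.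

Step 1
Reactants: 1 3,5-dimethoxybenzyl alcohol
Product: 2 3,5-dimethoxybenzyl pivalate
Conditions: PivCl, pyridine, DMAP (cat.), CH2Cl2, 0 °C → rt
Reagents that add atoms: pivaloyl chloride CC(C)(C)C(=O)Cl
Why: Standard acylation of a primary benzylic alcohol; with the ring oxygens methylated there is no competing O-acylation, and the pivalate is the simple hydroxyl protection that later tolerates TiCl4, BCl3 and 215 °C.

Step 2
Reactants: 2 3,5-dimethoxybenzyl pivalate
Product: 3 2,6-diformyl-3,5-dimethoxybenzyl pivalate
Conditions: Cl2CHOMe (5 equiv), TiCl4 (6 equiv), CH2Cl2, 0 °C → rt; then ice/H2O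
Reagents that add atoms: dichloromethyl methyl ether COC(Cl)Cl; water O
Why: Rieche formylation; the electrophile attacks the two carbons para to a methoxy group, which are the carbons flanking the side chain, whereas the carbon between the methoxy groups is only ortho-activated and the benzylic ester does not ionise because its cation would be meta to both donors. Excess reagent is planned because the first formyl group deactivates the ring.

Step 3
Reactants: 3 2,6-diformyl-3,5-dimethoxybenzyl pivalate
Product: 4 2,6-diformyl-3,5-dihydroxybenzyl pivalate
Conditions: BCl3 (3 equiv), CH2Cl2, −78 → 0 °C; then H2O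
Reagents that add atoms: none
Why: Chelation-controlled demethylation; BCl3 bridges each formyl oxygen and the neighbouring methoxy oxygen and cleaves only aryl methyl ethers ortho to a carbonyl group, which both methoxy groups of 3 are, while the pivalate and the aldehydes are left alone at low temperature.

Step 4
Reactants: 4 2,6-diformyl-3,5-dihydroxybenzyl pivalate; 5 ethyl (triphenylphosphoranylidene)acetate
Product: 7 (2,8-dioxo-2H,8H-pyrano[3,2-g]chromen-5-yl)methyl pivalate, via bis-cinnamate diester 6 (not isolated)
Conditions: 5 (2.4 equiv), PhNEt2, reflux (ca. 215 °C)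
Reagents that add atoms: none
Why: Wittig olefination of each salicylaldehyde unit gives the E-cinnamate 6, which at this temperature isomerises to the Z-ester and lactonises onto the ortho phenol with loss of ethanol (the classical one-pot coumarin synthesis). No stereocentre is formed.

Step 5
Reactants: 7 (2,8-dioxo-2H,8H-pyrano[3,2-g]chromen-5-yl)methyl pivalate; 8 3,5-dimethoxyphenylboronic acid
Product: 10 [(4R,6R)-4,6-bis(3,5-dimethoxyphenyl)-2,8-dioxo-3,4,6,7-tetrahydro-2H,8H-pyrano[3,2-g]chromen-5-yl]methyl pivalate, via mono-adduct 9 (not isolated)
Conditions: Rh(acac)(C2H4)2 (6 mol %), (R)-5,5'-bis(diphenylphosphino)-4,4'-bi-1,3-benzodioxole (6.6 mol %), 8 (6 equiv), 1,4-dioxane/H2O (10:1), 60 °C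
Reagents that add atoms: none
Why: Transmetalation of 8 to the hydroxo-rhodium bisphosphine complex gives an aryl–rhodium species (monovalent rhodium) that coordinates the C3=C4 bond of one coumarin and inserts it with the aryl group delivered to C4; water protonates the resulting rhodium enolate, releasing the lactone and the hydroxo complex, and the cycle repeats on the second enoate of 9. The closest known reaction type is the rhodium/bisphosphine-catalysed asymmetric 1,4-addition of arylboronic acids to coumarins (Hayashi–Miyaura reaction), which gives 4-arylchroman-2-ones; only the substrate is new, a bis-enoate with a substituent peri to both C4 carbons. No ring is closed. Each new stereocentre (C4 and C6, the later C3 atoms of furans B and A) is set by the chiral pocket of the bisphosphine, which shields one face of the flat coumarin; by analogy with simple coumarins the (R)-ligand should give R at both carbons, and the antipodal ligand is the remedy should the peri group reverse the sense. The two enoates are separated by the side-chain carbon, so the first centre should not bias the second; minor-face addition at either site then ends mainly in the meso (4R,6S) diastereomer, which is separable, and this raises the enantiomeric purity of the twofold-symmetric product (Horeau principle). The step needs 1,4- rather than 1,2-addition and insertion faster than protodeboronation: aryl–rhodium does not attack the lactone carbonyl, the pivalate is inert in the neutral aqueous medium, and the excess of 8 compensates for slow insertion next to the CH2OPiv group. The aryl group approaches perpendicular to the ring plane and ends pseudo-axial, so the in-plane peri group should slow the insertion without blocking it.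

Step 6
Reactants: 10 [(4R,6R)-4,6-bis(3,5-dimethoxyphenyl)-2,8-dioxo-3,4,6,7-tetrahydro-2H,8H-pyrano[3,2-g]chromen-5-yl]methyl pivalate
Product: 12 [(3S,4R,6R,7S)-3,7-dibromo-4,6-bis(3,5-dimethoxyphenyl)-2,8-dioxo-3,4,6,7-tetrahydro-2H,8H-pyrano[3,2-g]chromen-5-yl]methyl pivalate, via bis(silyl ketene acetal) 11 (not isolated)
Conditions: LiN(SiMe3)2 (2.4 equiv), Me3SiCl (3 equiv), THF, −78 °C; then NBS (2.05 equiv), THF, −78 °C
Reagents that add atoms: N-bromosuccinimide O=C1CCC(=O)N1Br
Why: Internal-quench enolisation gives the neutral bis(silyl ketene acetal) 11, which reacts with NBS at −78 °C far faster than the methoxyarenes and cannot exchange protons with the product, so over-bromination and ring bromination are avoided (α-halogenation of a lactone through its silyl ketene acetal). Bromine should enter anti to the pseudo-axial aryl group (3,4-trans and 6,7-trans); the configuration at these carbons is of no consequence.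

Step 7
Reactants: 12 [(3S,4R,6R,7S)-3,7-dibromo-4,6-bis(3,5-dimethoxyphenyl)-2,8-dioxo-3,4,6,7-tetrahydro-2H,8H-pyrano[3,2-g]chromen-5-yl]methyl pivalate
Product: 14 (2R,3R,5R,6R)-3,5-bis(3,5-dimethoxyphenyl)-4-(pivaloyloxymethyl)-2,3,5,6-tetrahydrobenzo[1,2-b:5,4-b']difuran-2,6-dicarboxylic acid, via ring-opened bis(bromo acid) 13 (not isolated)
Conditions: LiOH (6 equiv), THF/H2O (3:1), 0 °C → rt; then 1 M HCl to pH 2
Reagents that add atoms: lithium hydroxide [Li+].[OH-]
Why: Hydroxide opens the two aryl lactones within minutes at 0 °C, far faster than it attacks the hindered pivalate, and each ring C phenoxide then displaces the α-bromide of its carboxylate in a 5-exo-tet Williamson closure with inversion (Perkin-type coumarin-to-benzofuran ring contraction at the dihydro level). The C3 centres are not touched, and the intramolecular substitution should outrun intermolecular elimination.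

Step 8
Reactants: 14 (2R,3R,5R,6R)-3,5-bis(3,5-dimethoxyphenyl)-4-(pivaloyloxymethyl)-2,3,5,6-tetrahydrobenzo[1,2-b:5,4-b']difuran-2,6-dicarboxylic acid; 15 tris(4-methoxyphenyl)boroxine
Product: 17 [(2R,3R,5R,6R)-3,5-bis(3,5-dimethoxyphenyl)-2,6-bis(4-methoxyphenyl)-2,3,5,6-tetrahydrobenzo[1,2-b:5,4-b']difuran-4-yl]methyl pivalate, via bis(N-acyloxytetrachlorophthalimide) 16 (not isolated)
Conditions: N-hydroxytetrachlorophthalimide (2.2 equiv), N,N'-diisopropylcarbodiimide (2.2 equiv), DMAP (cat.), CH2Cl2, rt; evaporate; then 15 (2 equiv), NiCl2·6H2O (40 mol %), 4,7-diphenyl-1,10-phenanthroline (44 mol %), Et3N (20 equiv), 1,4-dioxane/DMF (10:1), 75 °C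
Reagents that add atoms: none
Why: Carbodiimide coupling gives the redox-active ester 16; 15 enters the boronate equilibrium in the wet amine medium and passes its aryl groups to nickel, the arylnickel species (monovalent nickel) reduces each ester by single-electron transfer, and loss of CO2 and tetrachlorophthalimide leaves an α-oxy C2 radical that is captured and coupled by reductive elimination from trivalent nickel (nickel-catalysed decarboxylative Suzuki–Miyaura arylation of redox-active esters of secondary acids). One molecule of 15 carries three aryl groups and so supplies both C2 substituents; the excess allows for three aryl groups per carboxyl, as the method uses. Each C2 centre is set by the neighbouring C3 aryl group: the planar radical is captured, and the aryl group delivered, on the face anti to it, which gives the trans arrangement (2R next to 3R).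

Step 9
Reactants: 17 [(2R,3R,5R,6R)-3,5-bis(3,5-dimethoxyphenyl)-2,6-bis(4-methoxyphenyl)-2,3,5,6-tetrahydrobenzo[1,2-b:5,4-b']difuran-4-yl]methyl pivalate
Product: 18 [(2R,3R,5R,6R)-3,5-bis(3,5-dimethoxyphenyl)-2,6-bis(4-methoxyphenyl)-2,3,5,6-tetrahydrobenzo[1,2-b:5,4-b']difuran-4-yl]methanol
Conditions: i-Bu2AlH (3 equiv), CH2Cl2, −78 °C; then aq. potassium sodium tartrate
Reagents that add atoms: none
Why: Reductive cleavage of the pivalate by the aluminium hydride; nothing else in 17 is reducible under these conditions.

Step 10
Reactants: 18 [(2R,3R,5R,6R)-3,5-bis(3,5-dimethoxyphenyl)-2,6-bis(4-methoxyphenyl)-2,3,5,6-tetrahydrobenzo[1,2-b:5,4-b']difuran-4-yl]methanol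
Product: 19 (2R,3R,5R,6R)-3,5-bis(3,5-dimethoxyphenyl)-2,6-bis(4-methoxyphenyl)-2,3,5,6-tetrahydrobenzo[1,2-b:5,4-b']difuran-4-carbaldehyde
Conditions: Dess–Martin periodinane, NaHCO3, CH2Cl2, 0 °C → rt
Reagents that add atoms: none
Why: Dess–Martin oxidation of a primary benzylic alcohol under buffered, non-acidic conditions; the electron-rich arenes and the benzylic C2–O bonds are untouched and over-oxidation is not possible.

Step 11
Reactants: 20 2,4-dimethoxybenzyl alcohol
Product: 21 diethyl (2,4-dimethoxybenzyl)phosphonate
Conditions: P(OEt)3, ZnI2, toluene, reflux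
Reagents that add atoms: triethyl phosphite CCOP(OCC)OCC
Why: Direct Michaelis–Arbuzov-type conversion of an electron-rich benzylic alcohol; ZnI2 activates the hydroxyl group, the phosphite displaces it and dealkylation gives the phosphonate.

Step 12
Reactants: 19 (2R,3R,5R,6R)-3,5-bis(3,5-dimethoxyphenyl)-2,6-bis(4-methoxyphenyl)-2,3,5,6-tetrahydrobenzo[1,2-b:5,4-b']difuran-4-carbaldehyde; 21 diethyl (2,4-dimethoxybenzyl)phosphonate
Product: 22 (2R,3R,5R,6R)-4-[(E)-2-(2,4-dimethoxyphenyl)ethenyl]-3,5-bis(3,5-dimethoxyphenyl)-2,6-bis(4-methoxyphenyl)-2,3,5,6-tetrahydrobenzo[1,2-b:5,4-b']difuran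
Conditions: 21 (1.5 equiv), KOt-Bu, THF, 0 °C → rt
Reagents that add atoms: none
Why: Horner–Wadsworth–Emmons olefination; the small phosphonate carbanion adds to the hindered, non-enolisable aldehyde and elimination should give the E-stilbene. The geometry is in any case irrelevant, since the next step protonates the alkene.

Step 13
Reactants: 22 (2R,3R,5R,6R)-4-[(E)-2-(2,4-dimethoxyphenyl)ethenyl]-3,5-bis(3,5-dimethoxyphenyl)-2,6-bis(4-methoxyphenyl)-2,3,5,6-tetrahydrobenzo[1,2-b:5,4-b']difuran
Product: 23 octa-O-methyl ether of 24 (all five stereocentres R)
Conditions: CF3CO2H, CH2Cl2, 0 °C → rt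
Reagents that add atoms: none
Why: Protonation occurs at the alkene carbon next to ring C, because only the other carbon gives a cation stabilised by ortho and para methoxy groups; that cation is attacked by the ortho carbon of a 3,5-dimethoxyphenyl group (intramolecular Friedel–Crafts alkylation closing the seven-membered ring), and the two aryl groups are homotopic, so either gives 23. The new methine is set by the ring system: the aryl group should sit pseudo-axial, away from the flanking ring B methoxy group and on the face opposite to C2 of furan B (its hydrogen trans to the C3 hydrogen of furan B). Because the alkylation is reversible in acid, this more stable arrangement, the one present in 24, should prevail.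

Step 14
Reactants: 23 octa-O-methyl ether of 24 (all five stereocentres R)
Product: 24 target CNP0154047.1
Conditions: BBr3 (excess), CH2Cl2, −78 → 0 °C; then MeOH, aq. NaHCO3
Reagents that add atoms: none
Why: Lewis-acid dealkylation of all eight aryl methyl ethers. The para-oxybenzylic C2–O bonds may ionise reversibly, but with no alkene left the only partner of a C2 cation is its own ring C oxygen, and re-closure gives the trans-dihydrofuran again under control of C3.

## Compound list

1 | 3,5-dimethoxybenzyl alcohol | COc1cc(CO)cc(OC)c1 | starting material
2 | 3,5-dimethoxybenzyl pivalate | COc1cc(COC(=O)C(C)(C)C)cc(OC)c1 | intermediate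
3 | 2,6-diformyl-3,5-dimethoxybenzyl pivalate | COc1cc(OC)c(C=O)c(COC(=O)C(C)(C)C)c1C=O | intermediate
4 | 2,6-diformyl-3,5-dihydroxybenzyl pivalate | Oc1cc(O)c(C=O)c(COC(=O)C(C)(C)C)c1C=O | intermediate
5 | ethyl (triphenylphosphoranylidene)acetate | CCOC(=O)C=P(c1ccccc1)(c1ccccc1)c1ccccc1 | starting material
6 | diethyl (2E,2'E)-3,3'-[4,6-dihydroxy-2-(pivaloyloxymethyl)-1,3-phenylene]diacrylate | CCOC(=O)/C=C/c1c(O)cc(O)c(/C=C/C(=O)OCC)c1COC(=O)C(C)(C)C | intermediate (not isolated)
7 | (2,8-dioxo-2H,8H-pyrano[3,2-g]chromen-5-yl)methyl pivalate (ring C bis-coumarin) | O=C1C=Cc2c(COC(=O)C(C)(C)C)c3C=CC(=O)Oc3cc2O1 | intermediate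
8 | 3,5-dimethoxyphenylboronic acid | COc1cc(OC)cc(B(O)O)c1 | starting material
9 | [(4R)-4-(3,5-dimethoxyphenyl)-2,8-dioxo-3,4-dihydro-2H,8H-pyrano[3,2-g]chromen-5-yl]methyl pivalate (mono-adduct) | O=C1C[C@H](c4cc(OC)cc(OC)c4)c2c(COC(=O)C(C)(C)C)c3C=CC(=O)Oc3cc2O1 | intermediate (not isolated)
10 | [(4R,6R)-4,6-bis(3,5-dimethoxyphenyl)-2,8-dioxo-3,4,6,7-tetrahydro-2H,8H-pyrano[3,2-g]chromen-5-yl]methyl pivalate | O=C1C[C@H](c4cc(OC)cc(OC)c4)c2c(COC(=O)C(C)(C)C)c3[C@@H](c4cc(OC)cc(OC)c4)CC(=O)Oc3cc2O1 | intermediate
11 | [(4R,6R)-4,6-bis(3,5-dimethoxyphenyl)-2,8-bis(trimethylsilyloxy)-4H,6H-pyrano[3,2-g]chromen-5-yl]methyl pivalate (bis(silyl ketene acetal)) | C[Si](C)(C)OC1=C[C@H](c4cc(OC)cc(OC)c4)c2c(COC(=O)C(C)(C)C)c3[C@@H](c4cc(OC)cc(OC)c4)C=C(O[Si](C)(C)C)Oc3cc2O1 | intermediate (not isolated)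
12 | [(3S,4R,6R,7S)-3,7-dibromo-4,6-bis(3,5-dimethoxyphenyl)-2,8-dioxo-3,4,6,7-tetrahydro-2H,8H-pyrano[3,2-g]chromen-5-yl]methyl pivalate (3,4-trans and 6,7-trans) | O=C1[C@@H](Br)[C@H](c4cc(OC)cc(OC)c4)c2c(COC(=O)C(C)(C)C)c3[C@@H](c4cc(OC)cc(OC)c4)[C@H](Br)C(=O)Oc3cc2O1 | intermediate
13 | (2S,2'S,3R,3'R)-3,3'-[4,6-dihydroxy-2-(pivaloyloxymethyl)-1,3-phenylene]bis[2-bromo-3-(3,5-dimethoxyphenyl)propanoic acid] (present as its lithium salt) | OC(=O)[C@@H](Br)[C@H](c4cc(OC)cc(OC)c4)c2c(COC(=O)C(C)(C)C)c([C@@H](c4cc(OC)cc(OC)c4)[C@H](Br)C(=O)O)c(O)cc2O | intermediate (not isolated)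
14 | (2R,3R,5R,6R)-3,5-bis(3,5-dimethoxyphenyl)-4-(pivaloyloxymethyl)-2,3,5,6-tetrahydrobenzo[1,2-b:5,4-b']difuran-2,6-dicarboxylic acid | OC(=O)[C@@H]1Oc2cc3c(c(COC(=O)C(C)(C)C)c2[C@H]1c1cc(OC)cc(OC)c1)[C@@H](c1cc(OC)cc(OC)c1)[C@H](C(=O)O)O3 | intermediate
15 | tris(4-methoxyphenyl)boroxine (2,4,6-tris(4-methoxyphenyl)-1,3,5,2,4,6-trioxatriborinane, the cyclic anhydride of 4-methoxyphenylboronic acid) | COc1ccc(cc1)B1OB(c2ccc(OC)cc2)OB(c2ccc(OC)cc2)O1 | starting material
16 | bis(4,5,6,7-tetrachloro-1,3-dioxoisoindolin-2-yl) (2R,3R,5R,6R)-3,5-bis(3,5-dimethoxyphenyl)-4-(pivaloyloxymethyl)-2,3,5,6-tetrahydrobenzo[1,2-b:5,4-b']difuran-2,6-dicarboxylate | O=C(ON4C(=O)c5c(Cl)c(Cl)c(Cl)c(Cl)c5C4=O)[C@@H]1Oc2cc3c(c(COC(=O)C(C)(C)C)c2[C@H]1c1cc(OC)cc(OC)c1)[C@@H](c1cc(OC)cc(OC)c1)[C@H](C(=O)ON1C(=O)c4c(Cl)c(Cl)c(Cl)c(Cl)c4C1=O)O3 | intermediate (not isolated)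
17 | [(2R,3R,5R,6R)-3,5-bis(3,5-dimethoxyphenyl)-2,6-bis(4-methoxyphenyl)-2,3,5,6-tetrahydrobenzo[1,2-b:5,4-b']difuran-4-yl]methyl pivalate | COc1ccc([C@@H]2Oc3cc4c(c(COC(=O)C(C)(C)C)c3[C@H]2c2cc(OC)cc(OC)c2)[C@@H](c2cc(OC)cc(OC)c2)[C@H](c2ccc(OC)cc2)O4)cc1 | intermediate
18 | [(2R,3R,5R,6R)-3,5-bis(3,5-dimethoxyphenyl)-2,6-bis(4-methoxyphenyl)-2,3,5,6-tetrahydrobenzo[1,2-b:5,4-b']difuran-4-yl]methanol | COc1ccc([C@@H]2Oc3cc4c(c(CO)c3[C@H]2c2cc(OC)cc(OC)c2)[C@@H](c2cc(OC)cc(OC)c2)[C@H](c2ccc(OC)cc2)O4)cc1 | intermediate
19 | (2R,3R,5R,6R)-3,5-bis(3,5-dimethoxyphenyl)-2,6-bis(4-methoxyphenyl)-2,3,5,6-tetrahydrobenzo[1,2-b:5,4-b']difuran-4-carbaldehyde | COc1ccc([C@@H]2Oc3cc4c(c(C=O)c3[C@H]2c2cc(OC)cc(OC)c2)[C@@H](c2cc(OC)cc(OC)c2)[C@H](c2ccc(OC)cc2)O4)cc1 | intermediate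
20 | 2,4-dimethoxybenzyl alcohol | COc1ccc(CO)c(OC)c1 | starting material
21 | diethyl (2,4-dimethoxybenzyl)phosphonate | CCOP(=O)(Cc1ccc(OC)cc1OC)OCC | intermediate
22 | (2R,3R,5R,6R)-4-[(E)-2-(2,4-dimethoxyphenyl)ethenyl]-3,5-bis(3,5-dimethoxyphenyl)-2,6-bis(4-methoxyphenyl)-2,3,5,6-tetrahydrobenzo[1,2-b:5,4-b']difuran | COc1ccc([C@@H]2Oc3cc4c(c(/C=C/c5ccc(OC)cc5OC)c3[C@H]2c2cc(OC)cc(OC)c2)[C@@H](c2cc(OC)cc(OC)c2)[C@H](c2ccc(OC)cc2)O4)cc1 | intermediate
23 | octa-O-methyl ether of 24 (all five stereocentres R) | COc1ccc([C@@H]2Oc3cc4c5c(c3[C@H]2c2cc(OC)cc(OC)c2)C[C@H](c2ccc(OC)cc2OC)c2c(OC)cc(OC)cc2[C@H]5[C@H](c2ccc(OC)cc2)O4)cc1 | intermediate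
24 | CNP0154047.1 (octaphenol; both dihydrofurans 2R,3R-trans, seven-ring methine R) | Oc1ccc([C@@H]2Oc3cc4c5c(c3[C@H]2c2cc(O)cc(O)c2)C[C@H](c2ccc(O)cc2O)c2c(O)cc(O)cc2[C@H]5[C@H](c2ccc(O)cc2)O4)cc1 | target

## Step count and least certain steps

Total step count: 14. Longest linear sequence: 13 steps (steps 1–10 and 12–14, from 1); step 11 is a one-step side branch.

**Step 5 (key step).** Most likely to go wrong is slow or incomplete insertion at the second enoate: each C4 carbon is peri to the pivaloyloxymethyl group, so protodeboronation of 8 may outrun the addition. Erosion of face selectivity by the same crowding is the second concern. The fallback separates bond formation from stereocontrol. It sets out from 7 and 8: an oxidative Heck arylation (Pd(OAc)2, 1,10-phenanthroline, O2, DMF, 80–100 °C; divalent palladium reoxidised by O2) can be forced thermally because no stereocentre is at stake, and would give the bis(4-arylcoumarin) F1. A copper hydride asymmetric 1,4-reduction (Cu(OAc)2, the appropriate enantiomer of 5,5'-bis[bis(3,5-di-tert-butyl-4-methoxyphenyl)phosphino]-4,4'-bi-1,3-benzodioxole, polymethylhydrosiloxane, t-BuOH, toluene) is a known reaction of 4-arylcoumarins in which the small hydride is little affected by the peri group. It would set both centres and come back to the route at 10.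

**Step 2.** Most likely to go wrong is the second formylation stalling, or straying to the carbon between the methoxy groups: the first formyl group, complexed to TiCl4, deactivates the ring and the remaining para position is flanked on both sides. The fallback uses bromine as a placeholder. It sets out from 2: NBS (2.1 equiv, MeCN, 0 °C → rt) would brominate both carbons para to methoxy to give the dibromide F2. A double Suzuki–Miyaura vinylation (potassium vinyltrifluoroborate, PdCl2(dppf), Cs2CO3, THF/H2O, 80 °C) would give the divinyl compound F3. Lemieux–Johnson cleavage (OsO4 cat., NaIO4, 2,6-lutidine, dioxane/H2O) would come back to the route at 3.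

**Step 8.** Most likely to go wrong is loss of the activated esters to the amine base at 75 °C before they are reduced (α-deprotonation next to the aryloxy group and expulsion of the N-oxide). The second concern is β-hydride loss from the C2–nickel intermediate or oxidation of the C2 radical: either aromatises the ring to a benzofuran and destroys C3. Incomplete coupling at one of the two sites is the third. The fallback is polar instead of radical. It sets out from 14: oxidative decarboxylation with Pb(OAc)4 (pyridine cat., benzene/THF, rt) would give the bis(2-acetoxy) acetal F4. BF3·OEt2 with potassium (4-methoxyphenyl)trifluoroborate (CH2Cl2/MeCN, −20 → 0 °C) would then transfer the aryl group to each oxocarbenium ion anti to the C3 aryl group, and the sequence comes back to the route at 17.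

**Step 13.** Most likely to go wrong is ionisation of the para-methoxybenzylic C2–O bonds under the acid needed to protonate the alkene, while the alkene is still present; this would divert the material into other ring closures. Incomplete face selectivity at the new methine, the only centre set neither by a catalyst nor by an adjacent substituent, is the second concern. The fallback reaches the same cation from a carbinol under much weaker acid. It sets out from 18: CBr4/PPh3 (CH2Cl2, 0 °C) would give the benzylic bromide F5. Zinc insertion (Zn dust, LiCl, THF) and addition of the benzylic zinc bromide to commercial 2,4-dimethoxybenzaldehyde (MgCl2, THF, rt) would give the carbinol F6 as a mixture of epimers. F6 should ionise with a catalytic Lewis acid (Sc(OTf)3, CH2Cl2, −40 °C), close the seven-membered ring reversibly and come back to the route at 23.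

**Step 14.** Most likely to go wrong is opening of the dihydrofurans by ionisation of their C2–O bonds under BBr3 without clean re-closure, above all in the unconstrained furan A. The fallback accepts the opening and rebuilds the rings separately. It sets out from 23: BBr3 (CH2Cl2, −78 → 0 °C) with an aqueous quench would deliver the ring-opened bis(benzylic alcohol) decaphenol F7. Dilute acid (HCl, MeOH, rt) would then re-close both furans through the para-quinone methides by 5-exo capture by the adjacent ring C phenol, trans to the C3 aryl groups, and come back to the route at 24.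

## Further compounds

F1 | step 5 | [4,6-bis(3,5-dimethoxyphenyl)-2,8-dioxo-2H,8H-pyrano[3,2-g]chromen-5-yl]methyl pivalate | O=C1C=C(c4cc(OC)cc(OC)c4)c2c(COC(=O)C(C)(C)C)c3C(c4cc(OC)cc(OC)c4)=CC(=O)Oc3cc2O1
F2 | step 2 | 2,6-dibromo-3,5-dimethoxybenzyl pivalate | COc1cc(OC)c(Br)c(COC(=O)C(C)(C)C)c1Br
F3 | step 2 | 2,6-diethenyl-3,5-dimethoxybenzyl pivalate | COc1cc(OC)c(C=C)c(COC(=O)C(C)(C)C)c1C=C
F4 | step 8 | [(3R,5R)-2,6-diacetoxy-3,5-bis(3,5-dimethoxyphenyl)-2,3,5,6-tetrahydrobenzo[1,2-b:5,4-b']difuran-4-yl]methyl pivalate (acetal epimers) | CC(=O)OC1Oc2cc3c(c(COC(=O)C(C)(C)C)c2[C@H]1c1cc(OC)cc(OC)c1)[C@@H](c1cc(OC)cc(OC)c1)C(OC(C)=O)O3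
F5 | step 13 | (2R,3R,5R,6R)-4-(bromomethyl)-3,5-bis(3,5-dimethoxyphenyl)-2,6-bis(4-methoxyphenyl)-2,3,5,6-tetrahydrobenzo[1,2-b:5,4-b']difuran | COc1ccc([C@@H]2Oc3cc4c(c(CBr)c3[C@H]2c2cc(OC)cc(OC)c2)[C@@H](c2cc(OC)cc(OC)c2)[C@H](c2ccc(OC)cc2)O4)cc1
F6 | step 13 | 1-(2,4-dimethoxyphenyl)-2-[(2R,3R,5R,6R)-3,5-bis(3,5-dimethoxyphenyl)-2,6-bis(4-methoxyphenyl)-2,3,5,6-tetrahydrobenzo[1,2-b:5,4-b']difuran-4-yl]ethanol (carbinol epimers) | COc1ccc([C@@H]2Oc3cc4c(c(CC(O)c5ccc(OC)cc5OC)c3[C@H]2c2cc(OC)cc(OC)c2)[C@@H](c2cc(OC)cc(OC)c2)[C@H](c2ccc(OC)cc2)O4)cc1
F7 | step 14 | ring-opened decaphenol of 24 with both C2–O bonds cleaved to 4-hydroxyphenyl carbinols (carbinol centres undefined; the three methine centres as in 24) | Oc1ccc(cc1)C(O)[C@H](c1cc(O)cc(O)c1)c1c(O)cc(O)c2c1C[C@H](c1ccc(O)cc1O)c1c(O)cc(O)cc1[C@H]2C(O)c1ccc(O)cc1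
A1 | alternative 1 | seven-ring and furan B core lacking furan A, as its methoxymethyl ether (three stereocentres R) | COCOc1cc2c3c(c1)C[C@H](c1ccc(OC)cc1OC)c1c(OC)cc(OC)cc1[C@H]3[C@H](c1ccc(OC)cc1)O2
A2 | alternative 1 | (R)-4-[2-(2-bromo-4,6-dimethoxyphenyl)-2-(2,4-dimethoxyphenyl)ethyl]-6-(methoxymethoxy)-2-(4-methoxyphenyl)benzofuran | COCOc1cc2oc(-c3ccc(OC)cc3)cc2c(C[C@H](c2ccc(OC)cc2OC)c2c(OC)cc(OC)cc2Br)c1
A3 | alternative 2 | dimethyl (2R,3S,5S,6R)-2,6-bis(4-methoxyphenyl)-4-(pivaloyloxymethyl)-2,3,5,6-tetrahydrobenzo[1,2-b:5,4-b']difuran-3,5-dicarboxylate (2,3-cis and 5,6-cis) | COc1ccc([C@@H]2Oc3cc4c(c(COC(=O)C(C)(C)C)c3[C@@H]2C(=O)OC)[C@H](C(=O)OC)[C@H](c2ccc(OC)cc2)O4)cc1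
A4 | alternative 2 | dimethyl 2,2'-[4,6-bis(4-methoxybenzyloxy)-2-(pivaloyloxymethyl)-1,3-phenylene]bis(diazoacetate) | COc1ccc(COc2cc(OCc3ccc(OC)cc3)c(C(=[N+]=[N-])C(=O)OC)c(COC(=O)C(C)(C)C)c2C(=[N+]=[N-])C(=O)OC)cc1
A5 | alternative 3 | (2R,3R,5R,6R)-3,5-bis(3,5-dimethoxyphenyl)-2,6-bis(4-methoxyphenyl)-4-[(triisopropylsilyloxy)methyl]-2,3,5,6-tetrahydrobenzo[1,2-b:5,4-b']difuran | COc1ccc([C@@H]2Oc3cc4c(c(CO[Si](C(C)C)(C(C)C)C(C)C)c3[C@H]2c2cc(OC)cc(OC)c2)[C@@H](c2cc(OC)cc(OC)c2)[C@H](c2ccc(OC)cc2)O4)cc1
A6 | alternative 3 | (2R,3R,5R,6R)-3,5-bis(3,5-dimethoxyphenyl)-4-[(triisopropylsilyloxy)methyl]-2,3,5,6-tetrahydrobenzo[1,2-b:5,4-b']difuran-2,6-dicarboxylic acid | OC(=O)[C@@H]1Oc2cc3c(c(CO[Si](C(C)C)(C(C)C)C(C)C)c2[C@H]1c1cc(OC)cc(OC)c1)[C@@H](c1cc(OC)cc(OC)c1)[C@H](C(=O)O)O3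
A7 | alternative 3 | 4-iodoanisole | COc1ccc(I)cc1
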